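## The problem

Compound 13 is a (2S)-flavanone. Its benzo ring A carries the ring oxygen O1 at C8a and methoxy groups at C8 and C7, pyranone ring C is fused to it, and ring B on C2 is a 3-hydroxy-4,5-dimethoxyphenyl group. The carbon skeleton is only a 1,3-diarylpropane, so the synthesis is decided by where ring C is closed, how three adjacent oxygens are placed on ring A, and how C2 is set. C2 is the only stereocentre and nothing else in the molecule can steer it, so it must come from a chiral catalyst, at most helped by a temporary partner centre at C4 that is erased when the ketone is made. Once the C4 ketone exists, C2 is fragile: base opens ring C by a retro-oxa-Michael reaction to the 2'-hydroxychalcone, which recloses without facial preference, and strong acid can ionise the benzylic C2–O1 bond. The ketone must therefore appear late and meet only near-neutral reagents afterwards. Ring B has one free phenol beside two methyl ethers, so that oxygen must stay distinguishable from every methoxy group and from any ring A phenol formed on the way. The enabling feature is that C8a–O1 and C8–OMe are adjacent C–O bonds flanked by C7–OMe: an aryne across C8–C8a can accept the C2 oxygen at C8a and an oxygen electrophile at C8, and a fluorine at C8a plus the acidified hydrogen at C8 suffice to generate it.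

## Retrosynthesis

**13 from 12.** The last bond cut is the O–CH2Ph bond of the ring B phenol, leading back to benzyl ether 12. Benzyl is preferred to silyl or acetal groups because it must survive a lithium amide, basic peroxide, carbonate with an alkyl halide and a periodinane, and then leave without enolising or opening the flavanone. The forward step must stop after the aryl benzyl ether is cleaved and spare C4=O and C2–O1.

**12 from 11.** The C4 carbonyl is taken back to the secondary alcohol of 11. With C4 as a carbinol, C2 is not β to a carbonyl group, so every basic operation can be placed before this point. Carrying the ketone further back would forbid both the methylation and the organolithium chemistry. The forward step is a mild, non-acidic oxidation, because the C4 carbinol sits on an ortho,para-dioxygenated ring and ionises easily.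

**11 from 10.** The O–CH3 bond at C8 is cut. The free C8 phenol of 10 is what the key step leaves behind, and a phenol is methylated selectively beside the C4 alcohol. Placing this step before the oxidation keeps carbonate away from the flavanone.

**10 from 5 (key disconnection).** Both C8a–O1 and C8–O are cut, which opens ring C and removes one ring A oxygen. The precursor 5 is an acyclic 1,3-diol with a 2-fluoro-4-methoxyphenyl group. Cutting O1–C2 instead would make the stereocentre in the ring-closing step, by substitution or conjugate addition, and put its configuration at risk. Cutting C8a–O1 alone would demand a 2-halo-3,4-dioxygenated ring A, which is harder to obtain. The forward reaction passes through the C8-lithiated species 6, aryne 7, the cyclised aryllithium 8 and boronate 9. It must favour intramolecular capture of the aryne and keep the aryl anion alive until it is borylated.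

**5 from 4.** The two carbinol C–H bonds are cut, giving the achiral 1,3-diketone 4. One catalytic reduction then sets both carbinol centres. Only the ring B carbinol (the future C2) must be enantiopure; the other becomes C4 and is oxidised away in 12. The forward step needs catalyst control of the same sense at both aryl ketones.

**4 from 2 and 3.** The C–C bond between the ring B carbonyl carbon and the central methylene (C2–C3 of the flavanone) is cut, a Claisen disconnection to ester 2 and methyl ketone 3. The reverse pairing would need a ring B acetophenone that is not at hand, whereas 3 is bought with the fluorine in place. The forward step must acylate the enolate of 3 without displacing the ortho fluorine.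

**2 from 1.** The benzyl ether is cut back to phenol 1, a one-step protection.

## Roads not taken

**Alternative 1:** Oxa-Povarov annulation, cutting C2–C3 and C4–C4a. The O-aryl mixed acetal A2 would be ionised by a chiral acid to an O-aryl oxocarbenium ion, ethoxyethyne A3 would add through its terminal carbon, and the cation at C4 would be captured by the free ortho carbon of ring A to give the 4-ethoxy-2H-chromene A1. Hydrolysis of the enol ether would give 12 directly.
- Merits: two C–C bonds, ring C and C2 in one step from simple pieces; C4 arrives at the ketone oxidation level; the ring A pattern is bought; closure can only occur at the one free ortho carbon, which is para to a methoxy group. The route would be two or three steps shorter than the chosen one.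
- Weak points: enantiocontrol would rest on a chiral counter-anion paired with a strongly stabilised, loosely bound oxocarbenium ion bearing the electron-rich ring B, and this is not established for ynol ether partners. A3 is acid-labile (hydration, oligomerisation). In A1 the C2–O1 bond is both benzylic and allylic to an enol ether, so the acid that forms it can re-ionise it and erase C2.
- Comparison: this road is better on convergence and step count. The chosen plan sets against that a stereocentre made by a dependable catalytic ketone reduction and never exposed to ionising conditions.

**Alternative 2:** Ortho-quinone methide hetero-Diels–Alder reaction, cutting C3–C4 and O1–C2. The salicylaldehyde acetal A5 would lose methanol under acid to give the methoxy ortho-quinone methide in its oxocarbenium form, which would add styrene A6 with inverse electron demand to give the 2,4-cis 4-methoxyflavan A4.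
- Merits: both ring C bonds form at once; polarity fixes the regiochemistry (the benzylic carbon of A6 bonds to oxygen); both partners are short to make; the ring A pattern is bought.
- Weak points: C4 emerges as a methyl ether, one oxidation level low. Turning a secondary benzylic methyl ether into a ketone next to a second benzylic C–H at C2 needs solvolysis through a benzylic cation (which can lose a proton toward the flavene) and then oxidation, so at least two further steps. A cationic cycloaddition to an unfunctionalised styrene gives a chiral catalyst no handle, and the electron-rich A6 tends to oligomerise under acid.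
- Comparison: overall length is similar, and this road builds ring C with C–C bond formation, which the chosen key step does not. The chosen plan also passes through a C4 carbinol (11), but as a free alcohol that one mild oxidation converts, and its C2 configuration does not depend on an unproven asymmetric cycloaddition.

**Alternative 3:** Friedel–Crafts closure, cutting C4–C4a. The activated acid A8 would acylate the free ortho carbon of its 2,3-dimethoxyphenoxy ring to give A7, which is the same compound as 12.
- Merits: the ring A oxygen triad is bought intact, so no C8 oxygenation or methylation is needed; closure para to a methoxy group is electronically favoured; no cryogenic organometallic step. The two routes share the final debenzylation.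
- Weak points: A8 must be made enantiopure by forming the C2–O1 bond through substitution with inversion at an electron-rich benzylic carbinol, using a hindered ortho-substituted phenol. Ionisation erodes the configuration there and β-elimination competes. A8 is a β-aryloxy acid, so loss of the phenol threatens under both basic ester cleavage and acidic acylation. The acylium ion can also close onto an ortho carbon of ring B to form a five-membered ketone, ring B being as electron-rich as ring A.
- Comparison: step counts are about equal, and this road avoids the two operations the chosen plan spends on the C8 oxygen (borylation–oxidation and methylation). The chosen plan makes the C2–O bond in a ketone reduction and never breaks it, and closes ring C under basic, non-ionising conditions where ring B cannot compete.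

Key step: step 4

Assumption: compounds 1 and 3 are taken as purchasable. The (S,S)-configured ruthenium catalyst is assumed to give (S)-carbinols from both aryl ketones, as it does from acetophenone.

## Route

Step 1
Reactants: 1 methyl 3-hydroxy-4,5-dimethoxybenzoate
Product: 2 methyl 3-(benzyloxy)-4,5-dimethoxybenzoate
Conditions: BnBr, K2CO3, DMF, 60 °C
Reagents that add atoms: benzyl bromide, BrCc1ccccc1
Why: Williamson etherification of the only acidic OH; the methyl ester and methyl ethers are inert to carbonate.

Step 2
Reactants: 3 1-(2-fluoro-4-methoxyphenyl)ethanone; 2 methyl 3-(benzyloxy)-4,5-dimethoxybenzoate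
Product: 4 1-[3-(benzyloxy)-4,5-dimethoxyphenyl]-3-(2-fluoro-4-methoxyphenyl)propane-1,3-dione
Conditions: 3, LiN(SiMe3)2 (2.5 equiv), THF, −78 °C; then 2, −78 °C to rt; 1 M HCl work-up
Reagents that add atoms: none
Why: Crossed Claisen condensation of a methyl ketone lithium enolate with a non-enolisable aryl ester, driven by deprotonation of the 1,3-diketone formed; keeping the mixture at or below room temperature should prevent the diketonate oxygen from displacing the ortho fluorine.

Step 3
Reactants: 4 1-[3-(benzyloxy)-4,5-dimethoxyphenyl]-3-(2-fluoro-4-methoxyphenyl)propane-1,3-dione
Product: 5 (1S,3S)-1-[3-(benzyloxy)-4,5-dimethoxyphenyl]-3-(2-fluoro-4-methoxyphenyl)propane-1,3-diol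
Conditions: RuCl(p-cymene)[(S,S)-TsDPEN] (3 mol%), HCO2H/Et3N (5:2), CH2Cl2, 35 °C
Reagents that add atoms: none
Why: Noyori–Ikariya asymmetric transfer hydrogenation, known for 1,3-diaryl-1,3-diketones; each aryl ketone is reduced under catalyst control with the aryl group edge-on to the arene ligand, so the (S,S) ligand should give the S carbinol at both carbons and hence the anti diol. The minor enantiomer of the first reduction ends mainly as the separable syn diastereomer, which should raise the enantiomeric purity of 5.

Step 4
Reactants: 5 (1S,3S)-1-[3-(benzyloxy)-4,5-dimethoxyphenyl]-3-(2-fluoro-4-methoxyphenyl)propane-1,3-diol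
Product: 10 (2S,4S)-2-[3-(benzyloxy)-4,5-dimethoxyphenyl]-7-methoxychromane-4,8-diol, via C8-lithiated dialkoxide 6 (not isolated), via aryne dialkoxide 7 (not isolated), via 8-lithiochroman alkoxide 8 (not isolated), via 8-boronate 9 (not isolated)
Conditions: n-BuLi (2.0 equiv), THF (0.02 M), −78 °C; lithium 2,2,6,6-tetramethylpiperidide (1.3 equiv), −78 °C, then −78 to 0 °C; B(OMe)3 (4 equiv), −78 °C to rt; 30% aq. H2O2, 0 °C to rt
Reagents that add atoms: hydrogen peroxide, OO (supplies the C8 oxygen; trimethyl borate, COB(OC)OC, enters only the unisolated boronate 9)
Why: n-BuLi converts 5 into its dialkoxide and the hindered amide removes the most acidic ring proton, the one between fluorine and methoxy (C8 in flavanone numbering), to give 6; on warming, 6 loses LiF rather than the much poorer leaving group methoxide and forms aryne 7 across C8–C8a. The alkoxide of the ring B carbinol adds to C8a and closes ring C in a six-membered exo-dig mode, the strained in-plane π bond lying outside the new ring, which leaves aryllithium 8 at C8; the benzylic alkoxide at C4 cannot compete because it could only form a four-membered ring. Regiochemistry is secured twice: the tether cannot reach C8, and the C7 methoxy group beside the aryne polarises it inductively so that a nucleophile adds to the remote carbon and the charge develops next to oxygen. Aryllithium 8 is flanked by O1 and OMe and is therefore less basic than the amide that would form from the liberated amine, so it should persist until B(OMe)3 converts it into boronate 9; basic H2O2 then brings about the usual 1,2-shift of the aryl group from boron to oxygen to give the C8 phenol. The closest known reaction type is the anionic cyclisation of tethered nucleophiles, including the hydroxyl group of 3-arylpropanols (which gives chromans), onto arynes made from ortho-metalated haloarenes with capture of the new aryl anion by an electrophile; lithiation, borylation and oxidation of 1,3-dialkoxyarenes is the standard way to 2,6-dialkoxyphenols. No stereocentre is formed: C2 and C4 are carried over from 5 because neither carbinol C–O bond is broken and nothing present can ionise or enolise them, so 10 is the 2,4-cis flavan-4-ol. The selectivity the step needs is intramolecular over intermolecular capture of 7, which high dilution, the non-nucleophilic amide and the absence of excess alkyllithium should secure.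

Step 5
Reactants: 10 (2S,4S)-2-[3-(benzyloxy)-4,5-dimethoxyphenyl]-7-methoxychromane-4,8-diol
Product: 11 (2S,4S)-2-[3-(benzyloxy)-4,5-dimethoxyphenyl]-7,8-dimethoxychroman-4-ol
Conditions: MeI, K2CO3, acetone, 50 °C
Reagents that add atoms: iodomethane, CI
Why: Williamson O-methylation; carbonate deprotonates only the phenol, so the secondary C4 alcohol stays free, and with no ketone present yet ring C cannot open under base.

Step 6
Reactants: 11 (2S,4S)-2-[3-(benzyloxy)-4,5-dimethoxyphenyl]-7,8-dimethoxychroman-4-ol
Product: 12 (2S)-2-[3-(benzyloxy)-4,5-dimethoxyphenyl]-7,8-dimethoxychroman-4-one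
Conditions: Dess–Martin periodinane, pyridine, CH2Cl2, 0 °C to rt
Reagents that add atoms: none
Why: Dess–Martin oxidation of a secondary benzylic alcohol; the pyridine buffer keeps the acetic acid released from ionising the electron-rich C4 carbinol, and the neutral, non-enolising medium leaves C2 untouched while the temporary C4 centre is erased.

Step 7
Reactants: 12 (2S)-2-[3-(benzyloxy)-4,5-dimethoxyphenyl]-7,8-dimethoxychroman-4-one
Product: 13 (2S)-2-(3-hydroxy-4,5-dimethoxyphenyl)-7,8-dimethoxychroman-4-one
Conditions: H2 (1 atm), 10% Pd/C, EtOAc, rt
Reagents that add atoms: none
Why: Hydrogenolysis of an aryl benzyl ether under neutral conditions, a standard final step for benzyl-protected flavanones; the ketone is deactivated by the ortho ring oxygen and the para methoxy group and the cyclic C2–O1 ether should cleave more slowly than the benzyl ether, so the reaction is stopped after one equivalent of hydrogen.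

## Compound list

1 | methyl 3-hydroxy-4,5-dimethoxybenzoate | COC(=O)c1cc(O)c(OC)c(OC)c1 | starting material
2 | methyl 3-(benzyloxy)-4,5-dimethoxybenzoate | COC(=O)c1cc(OCc2ccccc2)c(OC)c(OC)c1 | intermediate
3 | 1-(2-fluoro-4-methoxyphenyl)ethanone | CC(=O)c1ccc(OC)cc1F | starting material
4 | 1-[3-(benzyloxy)-4,5-dimethoxyphenyl]-3-(2-fluoro-4-methoxyphenyl)propane-1,3-dione | COc1cc(C(=O)CC(=O)c2ccc(OC)cc2F)cc(OCc2ccccc2)c1OC | intermediate
5 | (1S,3S)-1-[3-(benzyloxy)-4,5-dimethoxyphenyl]-3-(2-fluoro-4-methoxyphenyl)propane-1,3-diol | COc1cc([C@@H](O)C[C@H](O)c2ccc(OC)cc2F)cc(OCc2ccccc2)c1OC | intermediate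
6 | dilithium (1S,3S)-1-[3-(benzyloxy)-4,5-dimethoxyphenyl]-3-(2-fluoro-3-lithio-4-methoxyphenyl)propane-1,3-diolate | COc1cc([C@@H](O[Li])C[C@H](O[Li])c2ccc(OC)c([Li])c2F)cc(OCc2ccccc2)c1OC | intermediate
7 | dilithium (1S,3S)-1-[3-(benzyloxy)-4,5-dimethoxyphenyl]-3-(4-methoxy-2,3-didehydrophenyl)propane-1,3-diolate (aryne across C8–C8a) | COc1cc([C@@H](O[Li])C[C@H](O[Li])C2=CC=C(OC)C#C2)cc(OCc2ccccc2)c1OC | intermediate
8 | lithium (2S,4S)-2-[3-(benzyloxy)-4,5-dimethoxyphenyl]-8-lithio-7-methoxychroman-4-olate | COc1cc([C@@H]2C[C@H](O[Li])c3ccc(OC)c([Li])c3O2)cc(OCc2ccccc2)c1OC | intermediate
9 | lithium (2S,4S)-2-[3-(benzyloxy)-4,5-dimethoxyphenyl]-8-(dimethoxyboryl)-7-methoxychroman-4-olate | COc1cc([C@@H]2C[C@H](O[Li])c3ccc(OC)c(B(OC)OC)c3O2)cc(OCc2ccccc2)c1OC | intermediate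
10 | (2S,4S)-2-[3-(benzyloxy)-4,5-dimethoxyphenyl]-7-methoxychromane-4,8-diol | COc1cc([C@@H]2C[C@H](O)c3ccc(OC)c(O)c3O2)cc(OCc2ccccc2)c1OC | intermediate
11 | (2S,4S)-2-[3-(benzyloxy)-4,5-dimethoxyphenyl]-7,8-dimethoxychroman-4-ol | COc1cc([C@@H]2C[C@H](O)c3ccc(OC)c(OC)c3O2)cc(OCc2ccccc2)c1OC | intermediate
12 | (2S)-2-[3-(benzyloxy)-4,5-dimethoxyphenyl]-7,8-dimethoxychroman-4-one | COc1cc([C@@H]2CC(=O)c3ccc(OC)c(OC)c3O2)cc(OCc2ccccc2)c1OC | intermediate
13 | (2S)-2-(3-hydroxy-4,5-dimethoxyphenyl)-7,8-dimethoxychroman-4-one | COc1cc([C@@H]2CC(=O)c3ccc(OC)c(OC)c3O2)cc(O)c1OC | target

## Step count and risks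

Total: 7 steps. Longest linear sequence: 7 steps (1 to 13); ketone 3 enters at step 2.

**Step 4 (key step).** Three processes are most likely to go wrong:
- Intermolecular consumption of the aryne: lithium alkoxide aggregates are modest nucleophiles, so still-unreacted 6 may add to 7.
- Loss of the C8 carbanion before or after borylation, by proton transfer or by protodeboronation of the hindered 2,6-dioxygenated arylboron species under basic peroxide, which leaves hydrogen at C8.
- Metalation of the benzylic ether methylene or of ring B if base is in excess.

The fallback separates the two C–O bond formations and avoids a free aryne. It sets out from 5: the potassium alkoxide (KOt-Bu, DMSO, 80 °C) closes ring C by intramolecular nucleophilic aromatic substitution of the fluoride to give (2S,4S)-2-[3-(benzyloxy)-4,5-dimethoxyphenyl]-7-methoxychroman-4-ol F1. Should the base instead eliminate HF, only the same C8–C8a aryne can form and it closes to the same product. F1 is then converted to its lithium alkoxide and lithiated at C8 by directed ortho-metalation (n-BuLi, TMEDA, THF, 0 °C), the position between O1 and OMe being the most activated. B(OMe)3 followed by H2O2 returns the route at 10.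

**Step 2.** The electron-rich ester 2 is a sluggish acyl donor. If warming is needed, the diketonate oxygen may displace the ortho fluorine and close a chromone ring, or the enolate of 3 may self-condense. The fallback replaces acylation by aldol addition and oxidation. It sets out from 2: LiAlH4 (THF, 0 °C) gives [3-(benzyloxy)-4,5-dimethoxyphenyl]methanol F2, and MnO2 (CH2Cl2, rt) gives 3-(benzyloxy)-4,5-dimethoxybenzaldehyde F3. The lithium enolate of 3 (LiN(i-Pr)2, THF, −78 °C) adds to F3 rapidly at low temperature to give racemic 3-[3-(benzyloxy)-4,5-dimethoxyphenyl]-1-(2-fluoro-4-methoxyphenyl)-3-hydroxypropan-1-one F4. Dess–Martin oxidation returns the route at 4.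

**Step 3.** The diketone is largely enolised and both carbonyl groups are electron-rich, so the second reduction may stall. The β-hydroxy ketone may also dehydrate under the amine and be reduced at the alkene. The fallback changes the second reduction from catalyst control to substrate control. It sets out from 4: the transfer hydrogenation is stopped at the mono-reduced stage, where the more electrophilic ring B carbonyl should react first, giving (3S)-3-[3-(benzyloxy)-4,5-dimethoxyphenyl]-1-(2-fluoro-4-methoxyphenyl)-3-hydroxypropan-1-one F5. Hydroxyl-directed Evans–Saksena reduction (Me4NBH(OAc)3, MeCN/AcOH, −30 °C) delivers hydride intramolecularly to give the anti diol and returns the route at 5.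

**Step 7.** Over-reduction is the risk: hydrogenolysis of the benzylic C2–O1 bond with opening of ring C, or reduction of the aryl ketone, once the benzyl ether is gone. The fallback reverses the order of the last two operations so that no flavanone meets hydrogen and palladium. It sets out from 11: hydrogenolysis (H2, Pd/C, EtOAc) at the flavan-4-ol stage gives (2S,4S)-2-(3-hydroxy-4,5-dimethoxyphenyl)-7,8-dimethoxychroman-4-ol F6. MnO2 (CH2Cl2, rt) then oxidises the benzylic alcohol chemoselectively beside the phenol and arrives at 13.

## Further compounds

F1 | step 4 | (2S,4S)-2-[3-(benzyloxy)-4,5-dimethoxyphenyl]-7-methoxychroman-4-ol | COc1cc([C@@H]2C[C@H](O)c3ccc(OC)cc3O2)cc(OCc2ccccc2)c1OC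
F2 | step 2 | [3-(benzyloxy)-4,5-dimethoxyphenyl]methanol | OCc1cc(OCc2ccccc2)c(OC)c(OC)c1
F3 | step 2 | 3-(benzyloxy)-4,5-dimethoxybenzaldehyde | O=Cc1cc(OCc2ccccc2)c(OC)c(OC)c1
F4 | step 2 | racemic 3-[3-(benzyloxy)-4,5-dimethoxyphenyl]-1-(2-fluoro-4-methoxyphenyl)-3-hydroxypropan-1-one | COc1cc(C(O)CC(=O)c2ccc(OC)cc2F)cc(OCc2ccccc2)c1OC
F5 | step 3 | (3S)-3-[3-(benzyloxy)-4,5-dimethoxyphenyl]-1-(2-fluoro-4-methoxyphenyl)-3-hydroxypropan-1-one | COc1cc([C@@H](O)CC(=O)c2ccc(OC)cc2F)cc(OCc2ccccc2)c1OC
F6 | step 7 | (2S,4S)-2-(3-hydroxy-4,5-dimethoxyphenyl)-7,8-dimethoxychroman-4-ol | COc1cc([C@@H]2C[C@H](O)c3ccc(OC)c(OC)c3O2)cc(O)c1OC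
A1 | alternative 1 | (2S)-2-[3-(benzyloxy)-4,5-dimethoxyphenyl]-4-ethoxy-7,8-dimethoxy-2H-chromene | CCOC1=C[C@@H](c2cc(OC)c(OC)c(OCc3ccccc3)c2)Oc2c1ccc(OC)c2OC
A2 | alternative 1 | racemic 1-(benzyloxy)-5-[(2,3-dimethoxyphenoxy)(methoxy)methyl]-2,3-dimethoxybenzene | COC(Oc1cccc(OC)c1OC)c1cc(OC)c(OC)c(OCc2ccccc2)c1
A3 | alternative 1 | ethoxyethyne | CCOC#C
A4 | alternative 2 | (2S,4S)-2-[3-(benzyloxy)-4,5-dimethoxyphenyl]-4,7,8-trimethoxychromane | COc1cc([C@@H]2C[C@H](OC)c3ccc(OC)c(OC)c3O2)cc(OCc2ccccc2)c1OC
A5 | alternative 2 | 6-(dimethoxymethyl)-2,3-dimethoxyphenol | COC(OC)c1ccc(OC)c(OC)c1O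
A6 | alternative 2 | 1-(benzyloxy)-5-ethenyl-2,3-dimethoxybenzene | C=Cc1cc(OC)c(OC)c(OCc2ccccc2)c1
A7 | alternative 3 | (2S)-2-[3-(benzyloxy)-4,5-dimethoxyphenyl]-7,8-dimethoxychroman-4-one | COc1cc([C@@H]2CC(=O)c3ccc(OC)c(OC)c3O2)cc(OCc2ccccc2)c1OC
A8 | alternative 3 | (3S)-3-[3-(benzyloxy)-4,5-dimethoxyphenyl]-3-(2,3-dimethoxyphenoxy)propanoic acid | COc1cc([C@H](CC(=O)O)Oc2cccc(OC)c2OC)cc(OCc2ccccc2)c1OC
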